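**Retrosynthetic overview**
1. Labdane numbering: ring A = C1–C5 and C10, ring B = C5–C10, C19 = ester carbon on C4, C20 = methyl on C10, C17 = methyl on C8, side chain = C11–C16.
2. Late disconnections: the O-acetyl group; a temporary ring-B ketone at C7 (removed by Luche reduction and ionic hydrogenolysis); and C9–C11 (Stork–Danheiser addition of the C11–C16 organolithium to a ring-B vinylogous ester).
3. Key disconnection: C5–C10 and C8=C9 together, which unfolds both rings to an open-chain enone diester. In the forward direction one base-triggered Michael/Dieckmann bicyclization closes ring A first (C10 to C5) and ring B second (C8 to C9).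
4. Enabling feature: alkene carbon C9 of ring B is bonded to quaternary C10. C5 lies between two methyl-bearing quaternary carbons (C4, C10), each carrying a carboxyl-level carbon (C19, C9). With C9 as an ester and a ketone lent to C7, the path C9–C10–C5–C6–C7 is a consonant 1,5-dicarbonyl: C10 and C8 are nucleophiles, C5 and C9 are electrophiles, and C8=C9 is the enol of a 2-methylcyclohexane-1,3-dione.
5. The only lasting stereocentre of the open chain, quaternary C4, comes from methyl (R)-3-hydroxybutanoate by two Fráter–Seebach alkylations and steers C10 and C5.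

Key step: step 7

Remark: stereocentres that are later erased form as mixtures and are left undefined. These are the ester α-carbon C10 before the key step and the carbinol carbons C9 and C7 of two late intermediates. The ring-B 1,3-dione is drawn as its C9 enol.

Step 1
Reactants: 1 methyl (R)-3-hydroxybutanoate; 2 allyl bromide
Product: 4 methyl (2R)-2-[(1R)-1-hydroxyethyl]pent-4-enoate, via dilithio dianion 3 (not isolated)
Conditions: LiN(iPr)2 (LDA, 2.2 equiv), THF, −78 to −20 °C; 2, DMPU, −78 to 0 °C; 1 M HCl quench
Reagents that add atoms: allyl bromide (2), C=CCBr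
Why: Fráter–Seebach alkylation: the lithium-chelated alkoxide/enolate dianion is attacked on the face away from the carbinol methyl group, which should set the α-centre anti to the hydroxyl (2R,3R).

Step 2
Reactants: 4 methyl (2R)-2-[(1R)-1-hydroxyethyl]pent-4-enoate
Product: 6 methyl (2S)-2-[(1R)-1-hydroxyethyl]-2-methylpent-4-enoate, via dilithio dianion 5 (not isolated)
Conditions: LiN(iPr)2 (2.5 equiv), THF, −78 to 0 °C; MeI, DMPU, −78 to 0 °C; 1 M HCl quench
Reagents that add atoms: iodomethane, CI
Why: Second Fráter–Seebach alkylation: MeI enters the same face of the chelate, so quaternary C4 should form with S configuration, and the minor diastereomer can be removed here while the carbinol centre is still present.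

Step 3
Reactants: 6 methyl (2S)-2-[(1R)-1-hydroxyethyl]-2-methylpent-4-enoate
Product: 7 methyl (2S)-2-methyl-2-[(1R)-1-(trimethylsilyloxy)ethyl]pent-4-enoate
Conditions: TMSCl, imidazole, CH2Cl2, 0 °C to rt
Reagents that add atoms: chlorotrimethylsilane, C[Si](C)(C)Cl
Why: Routine silylation masks the hydroxyl so that it consumes neither borane nor base in the next step.

Step 4
Reactants: 7 methyl (2S)-2-methyl-2-[(1R)-1-(trimethylsilyloxy)ethyl]pent-4-enoate; 8 methyl 2-bromopropanoate (racemic)
Product: 11 dimethyl (2S)-2-[(1R)-1-hydroxyethyl]-2,6-dimethylheptanedioate (epimers at C6 = labdane C10), via B-alkyl borane 9 (not isolated), via silyl-protected diester 10 (not isolated)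
Conditions: 9-BBN-H, THF, 0 °C to rt; 8, t-BuOK, t-BuOH/THF, 0 °C; 1 M HCl, MeOH, rt
Reagents that add atoms: methyl 2-bromopropanoate (8), COC(=O)C(C)Br
Why: Anti-Markovnikov hydroboration of the only alkene, then the Brown α-alkylation of an α-bromo ester (enolate adds to boron, 1,2-migration of the primary alkyl group displaces bromide, protonolysis), should forge C1–C10; both C10 epimers are acceptable because this centre is enolized in step 7, and the acidic methanol work-up removes the silyl ether.

Step 5
Reactants: 11 dimethyl (2S)-2-[(1R)-1-hydroxyethyl]-2,6-dimethylheptanedioate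
Product: 12 dimethyl (2S)-2-ethenyl-2,6-dimethylheptanedioate
Conditions: Burgess reagent (MeO2CN(−)SO2N(+)Et3), toluene, 80 °C
Reagents that add atoms: none
Why: Burgess dehydration (syn elimination of the sulfamate): C4 is quaternary, so the carbinol carbon has β-hydrogens only on its methyl group and only the vinyl group (C5=C6) can form; the auxiliary carbinol centre is erased after it has set C4.

Step 6
Reactants: 12 dimethyl (2S)-2-ethenyl-2,6-dimethylheptanedioate; 13 pent-1-en-3-one
Product: 14 dimethyl (2S)-2,6-dimethyl-2-[(1E)-3-oxopent-1-en-1-yl]heptanedioate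
Conditions: RuCl2(H2IMes)(=CH-C6H4-2-OiPr) (second-generation Hoveyda–Grubbs catalyst, 5 mol %), 13 (3 equiv), CH2Cl2, 40 °C
Reagents that add atoms: pent-1-en-3-one (13), C=CC(=O)CC
Why: Olefin cross-metathesis: the vinyl group on quaternary C4 does not homodimerize and should pair with the electron-poor vinyl ketone to give the conjugated (E)-enone, with both esters inert.

Step 7
Reactants: 14 dimethyl (2S)-2,6-dimethyl-2-[(1E)-3-oxopent-1-en-1-yl]heptanedioate
Product: 16 methyl (1S,4aS,8aR)-5-hydroxy-1,4a,6-trimethyl-7-oxo-1,2,3,4,4a,7,8,8a-octahydronaphthalene-1-carboxylate (C9 enol of the C7/C9 dione), via Michael adduct 15 (not isolated)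
Conditions: KN(SiMe3)2 (KHMDS, 1.3 equiv), THF (0.01 M), −78 to 40 °C; 1 M HCl
Reagents that add atoms: none
Why: KHMDS first takes the most acidic C8–H (a cross-conjugated dienolate with no partner within reach), and proton shuttling by HN(SiMe3)2 opens the tautomeric C10 ester enolate with an intact enone, which adds to C5 (Michael addition, ring A, 6-(enolexo)-exo-trig); the ketone enolate then moves from C6 to C8, C8 acylates at C9 (Dieckmann-type Claisen closure, ring B, 6-(enolendo)-exo-trig), and loss of methoxide with deprotonation of the 2-methyl-1,3-dione makes the sequence irreversible. The closest known reaction types are the Michael–Claisen (dimedone-type) annulation of ester carbanions with enones, the double Michael/Dieckmann double annulation that gives trans-decalins with a CH flanked by two quaternary carbons, and the base-induced closure of 5-oxoheptanoates to 2-methylcyclohexane-1,3-dione. C10 is controlled by C4 in a chair-like Michael transition state with the (E)-enone arm equatorial: the bulky potassium-bound enolate terminus C9 avoids the axial site between C4 and C6, so C20 goes axial, and the flat CO2Me rather than the CH3 of C4 takes the site syn-axial to it, which makes the two esters of 15 trans (C4 and C10 of like configuration). C5, flanked in 15 by two constitutionally alike groups, becomes a stereocentre only in the second closure, where C8 reaches the equatorial C9 ester through a strain-free trans-decalin chair, so that H5 ends up axial and trans to C20. The regioselectivity needed is secured by ring size and reversibility: C4 bears no hydrogen (no γ-deprotonation), before ring A exists no enolate finds an electrophile within a five- to seven-membered ring except C10/C5 and C10/C19, the C10-to-C19 Dieckmann product is a non-enolizable β-keto ester that reverts, and C6 could only close four-membered rings. The chemoselectivity between the two esters is secured by position: C19 is axial and shielded by the syn-axial C20 methyl, whereas C9 is equatorial.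

Step 8
Reactants: 16 methyl (1S,4aS,8aR)-5-hydroxy-1,4a,6-trimethyl-7-oxo-1,2,3,4,4a,7,8,8a-octahydronaphthalene-1-carboxylate
Product: 17 methyl (1S,4aS,8aR)-1,4a,6-trimethyl-7-(2-methylpropoxy)-5-oxo-1,2,3,4,4a,5,8,8a-octahydronaphthalene-1-carboxylate
Conditions: i-BuOH, TsOH·H2O (cat.), toluene, reflux, Dean–Stark trap
Reagents that add atoms: 2-methylpropan-1-ol, CC(C)CO
Why: Acid-catalysed vinylogous esterification of an unsymmetrical 1,3-dione: the alcohol should attack the open C7 carbonyl and not C9 next to quaternary C10, which leaves the carbonyl at C9 as the Stork–Danheiser step requires; the hindered axial C19 ester does not exchange.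

Step 9
Reactants: 18 (2E)-3-methylpent-2-en-4-yn-1-ol
Product: 19 triethyl{[(2E)-3-methylpent-2-en-4-yn-1-yl]oxy}silane
Conditions: TESCl, imidazole, CH2Cl2, 0 °C to rt
Reagents that add atoms: chlorotriethylsilane, CC[Si](CC)(CC)Cl
Why: Routine silylation gives an ether that survives borane and alkyllithium reagents and falls off in dilute acid.

Step 10
Reactants: 19 triethyl{[(2E)-3-methylpent-2-en-4-yn-1-yl]oxy}silane
Product: 20 triethyl{[(2E)-3-methylpenta-2,4-dien-1-yl]oxy}silane
Conditions: H2 (1 atm), Pd/CaCO3 poisoned with Pb(OAc)2 (Lindlar catalyst), quinoline, hexane, rt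
Reagents that add atoms: none
Why: Lindlar semihydrogenation of the terminal alkyne should stop at the vinyl group and leave the (E)-trisubstituted alkene untouched.

Step 11
Reactants: 20 triethyl{[(2E)-3-methylpenta-2,4-dien-1-yl]oxy}silane
Product: 22 (3E)-3-methyl-5-(triethylsilyloxy)pent-3-en-1-ol, via side-chain borane 21 (not isolated)
Conditions: 9-BBN-H, THF, 0 °C to rt; NaOH, H2O2, 0 °C
Reagents that add atoms: hydrogen peroxide, OO
Why: Hydroboration–oxidation: the bulky borane should add only to the monosubstituted vinyl end of the diene, with boron on the terminal carbon (C11), so the trisubstituted alkene keeps its E geometry.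

Step 12
Reactants: 22 (3E)-3-methyl-5-(triethylsilyloxy)pent-3-en-1-ol
Product: 23 {[(2E)-5-iodo-3-methylpent-2-en-1-yl]oxy}triethylsilane
Conditions: I2, PPh3, imidazole, CH2Cl2, 0 °C
Reagents that add atoms: iodine, II
Why: Appel iodination of the primary homoallylic alcohol; imidazole buffers the medium so that the silyl ether survives.

Step 13
Reactants: 23 {[(2E)-5-iodo-3-methylpent-2-en-1-yl]oxy}triethylsilane; 17 methyl (1S,4aS,8aR)-1,4a,6-trimethyl-7-(2-methylpropoxy)-5-oxo-1,2,3,4,4a,5,8,8a-octahydronaphthalene-1-carboxylate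
Product: 26 methyl (1S,4aS,8aR)-5-[(3E)-5-hydroxy-3-methylpent-3-en-1-yl]-1,4a,6-trimethyl-7-oxo-1,2,3,4,4a,7,8,8a-octahydronaphthalene-1-carboxylate, via organolithium 24 (not isolated), via tertiary carbinol 25 (not isolated)
Conditions: 23 (1.5 equiv), t-BuLi (3.0 equiv), Et2O/pentane, −78 °C; 17, THF, −78 to 0 °C; 1 M HCl, THF, rt
Reagents that add atoms: none
Why: Stork–Danheiser sequence: iodine–lithium exchange gives the primary alkyllithium, which adds 1,2 to the C9 carbonyl of the vinylogous ester (quaternary C10 has no α-hydrogen, so no enolization, and the axial C19 ester is far less accessible); aqueous acid then ionizes the tertiary allylic carbinol, hydrolyses the enol ether to the C7 ketone with the alkene back at C8=C9, and cleaves the triethylsilyl ether.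

Step 14
Reactants: 26 methyl (1S,4aS,8aR)-5-[(3E)-5-hydroxy-3-methylpent-3-en-1-yl]-1,4a,6-trimethyl-7-oxo-1,2,3,4,4a,7,8,8a-octahydronaphthalene-1-carboxylate
Product: 27 methyl (1S,4aS,8aR)-5-[(3E)-5-acetoxy-3-methylpent-3-en-1-yl]-1,4a,6-trimethyl-7-oxo-1,2,3,4,4a,7,8,8a-octahydronaphthalene-1-carboxylate
Conditions: Ac2O, pyridine, DMAP (cat.), CH2Cl2, 0 °C to rt
Reagents that add atoms: acetic anhydride, CC(=O)OC(C)=O
Why: Routine acetylation of the only hydroxyl group; the acetate also makes the side-chain allylic C–O bond harder to ionize in step 16.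

Step 15
Reactants: 27 methyl (1S,4aS,8aR)-5-[(3E)-5-acetoxy-3-methylpent-3-en-1-yl]-1,4a,6-trimethyl-7-oxo-1,2,3,4,4a,7,8,8a-octahydronaphthalene-1-carboxylate
Product: 28 methyl (1S,4aS,8aR)-5-[(3E)-5-acetoxy-3-methylpent-3-en-1-yl]-7-hydroxy-1,4a,6-trimethyl-1,2,3,4,4a,7,8,8a-octahydronaphthalene-1-carboxylate (epimers at C7)
Conditions: NaBH4, CeCl3·7H2O, MeOH, 0 °C
Reagents that add atoms: none
Why: Luche reduction should give clean 1,2-reduction of the enone without touching either ester; the configuration of the new C7 carbinol is irrelevant because the oxygen leaves in the next step.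

Step 16
Reactants: 28 methyl (1S,4aS,8aR)-5-[(3E)-5-acetoxy-3-methylpent-3-en-1-yl]-7-hydroxy-1,4a,6-trimethyl-1,2,3,4,4a,7,8,8a-octahydronaphthalene-1-carboxylate
Product: 29 methyl (1S,4aS,8aR)-5-[(3E)-5-acetoxy-3-methylpent-3-en-1-yl]-1,4a,6-trimethyl-1,2,3,4,4a,7,8,8a-octahydronaphthalene-1-carboxylate (target)
Conditions: Et3SiH (5 equiv), BF3·OEt2 (1.2 equiv), CH2Cl2, −78 °C
Reagents that add atoms: none
Why: Ionic hydrogenolysis of an allylic alcohol (silane/Lewis acid, Kursanov–Parnes type): the ring carbinol should ionize at low temperature to the fully alkylated C7–C8–C9 allyl cation far more readily than the primary allylic acetate, and hydride goes to the less hindered secondary terminus C7, which leaves the tetrasubstituted C8=C9 alkene in place.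

**Compound list**
1 | methyl (R)-3-hydroxybutanoate | C[C@@H](O)CC(=O)OC | starting material
2 | allyl bromide | C=CCBr | starting material
3 | dilithio dianion of 1 | C[C@@H](O[Li])C=C(OC)O[Li] | intermediate
4 | methyl (2R)-2-[(1R)-1-hydroxyethyl]pent-4-enoate | COC(=O)[C@H](CC=C)[C@@H](C)O | intermediate
5 | dilithio dianion of 4 | C[C@@H](O[Li])C(CC=C)=C(OC)O[Li] | intermediate
6 | methyl (2S)-2-[(1R)-1-hydroxyethyl]-2-methylpent-4-enoate | COC(=O)[C@@](C)(CC=C)[C@@H](C)O | intermediate
7 | methyl (2S)-2-methyl-2-[(1R)-1-(trimethylsilyloxy)ethyl]pent-4-enoate | COC(=O)[C@@](C)(CC=C)[C@@H](C)O[Si](C)(C)C | intermediate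
8 | methyl 2-bromopropanoate (racemic) | COC(=O)C(C)Br | starting material
9 | B-alkyl-9-BBN adduct of 7 (boron on C1) | COC(=O)[C@@](C)(CCCB1C2CCCC1CCC2)[C@@H](C)O[Si](C)(C)C | intermediate
10 | dimethyl (2S)-2,6-dimethyl-2-[(1R)-1-(trimethylsilyloxy)ethyl]heptanedioate | COC(=O)[C@@](C)(CCCC(C)C(=O)OC)[C@@H](C)O[Si](C)(C)C | intermediate
11 | dimethyl (2S)-2-[(1R)-1-hydroxyethyl]-2,6-dimethylheptanedioate | COC(=O)[C@@](C)(CCCC(C)C(=O)OC)[C@@H](C)O | intermediate
12 | dimethyl (2S)-2-ethenyl-2,6-dimethylheptanedioate | COC(=O)[C@@](C)(CCCC(C)C(=O)OC)C=C | intermediate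
13 | pent-1-en-3-one | C=CC(=O)CC | starting material
14 | dimethyl (2S)-2,6-dimethyl-2-[(1E)-3-oxopent-1-en-1-yl]heptanedioate | COC(=O)[C@@](C)(CCCC(C)C(=O)OC)/C=C/C(=O)CC | intermediate
15 | dimethyl (1S,3S)-1,3-dimethyl-2-(2-oxobutyl)cyclohexane-1,3-dicarboxylate (ring A, esters trans) | COC(=O)[C@@]1(C)CCC[C@](C)(C(=O)OC)C1CC(=O)CC | intermediate
16 | methyl (1S,4aS,8aR)-5-hydroxy-1,4a,6-trimethyl-7-oxo-1,2,3,4,4a,7,8,8a-octahydronaphthalene-1-carboxylate | COC(=O)[C@@]1(C)CCC[C@]2(C)C(O)=C(C)C(=O)C[C@@H]12 | intermediate
17 | methyl (1S,4aS,8aR)-1,4a,6-trimethyl-7-(2-methylpropoxy)-5-oxo-1,2,3,4,4a,5,8,8a-octahydronaphthalene-1-carboxylate | COC(=O)[C@@]1(C)CCC[C@]2(C)C(=O)C(C)=C(OCC(C)C)C[C@@H]12 | intermediate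
18 | (2E)-3-methylpent-2-en-4-yn-1-ol | C#C/C(C)=C/CO | starting material
19 | triethyl{[(2E)-3-methylpent-2-en-4-yn-1-yl]oxy}silane | C#C/C(C)=C/CO[Si](CC)(CC)CC | intermediate
20 | triethyl{[(2E)-3-methylpenta-2,4-dien-1-yl]oxy}silane | C=C/C(C)=C/CO[Si](CC)(CC)CC | intermediate
21 | B-alkyl-9-BBN adduct of 20 (boron on C11) | B1(CC/C(C)=C/CO[Si](CC)(CC)CC)C2CCCC1CCC2 | intermediate
22 | (3E)-3-methyl-5-(triethylsilyloxy)pent-3-en-1-ol | OCC/C(C)=C/CO[Si](CC)(CC)CC | intermediate
23 | {[(2E)-5-iodo-3-methylpent-2-en-1-yl]oxy}triethylsilane | ICC/C(C)=C/CO[Si](CC)(CC)CC | intermediate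
24 | (3E)-3-methyl-5-(triethylsilyloxy)pent-3-en-1-yllithium | [Li]CC/C(C)=C/CO[Si](CC)(CC)CC | intermediate
25 | C9 tertiary carbinol from 24 and 17 (epimers at C9) | COC(=O)[C@@]1(C)CCC[C@]2(C)C(O)(CC/C(C)=C/CO[Si](CC)(CC)CC)C(C)=C(OCC(C)C)C[C@@H]12 | intermediate
26 | methyl 15-hydroxy-7-oxolabda-8,13E-dien-19-oate | COC(=O)[C@@]1(C)CCC[C@]2(C)C(CC/C(C)=C/CO)=C(C)C(=O)C[C@@H]12 | intermediate
27 | methyl 15-acetoxy-7-oxolabda-8,13E-dien-19-oate | COC(=O)[C@@]1(C)CCC[C@]2(C)C(CC/C(C)=C/COC(C)=O)=C(C)C(=O)C[C@@H]12 | intermediate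
28 | methyl 15-acetoxy-7-hydroxylabda-8,13E-dien-19-oate (epimers at C7) | COC(=O)[C@@]1(C)CCC[C@]2(C)C(CC/C(C)=C/COC(C)=O)=C(C)C(O)C[C@@H]12 | intermediate
29 | methyl 15-acetoxylabda-8,13E-dien-19-oate (4S,5R,10S) | COC(=O)[C@@]1(C)CCC[C@]2(C)C(CC/C(C)=C/COC(C)=O)=C(C)CC[C@@H]12 | target

**Total step count:** 16.
**Longest linear sequence:** 12 steps (steps 1–8 and 13–16).

**Steps most likely to fail**

**Step 7.**
- What may go wrong: enolization at C10 may be too slow beside the more acidic enone, so that intermolecular Michael addition takes over. The relative configuration at C4/C10 may be poorly controlled, or acylation may leak to the axial ester and give a cis ring fusion.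
- Fallback: radical instead of anionic closure of ring A, with the two rings closed in separate operations. It sets out from 12.
- Deprotonation at C10, the only acidic C–H (LiN(iPr)2, THF, −78 °C), followed by CBr4 should give the tertiary α-bromo diester F1.
- Cross-metathesis with 13 as in step 6 should give the bromo enone F2.
- Slow addition of Bu3SnH/AIBN (toluene, 80 °C) should trigger a 6-exo conjugate addition of the tertiary α-ester radical to C5 and give keto diester 15, now isolated.
- NaOMe in MeOH/toluene at reflux then closes ring B (Dieckmann), and the route is rejoined at 16.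

**Step 13.**
- What may go wrong: addition to the hindered C9 carbonyl may be sluggish. The organolithium may attack the C19 ester instead, or decay by loss of silanolate.
- Fallback: cross-coupling instead of carbonyl addition, with the C7 oxygen removed before the side chain arrives. It sets out from 16.
- Tf2O and 2,6-lutidine (CH2Cl2, −78 °C) should sulfonylate the less hindered oxygen and give the 7-triflyloxy enone F3.
- H2, Pd/C and NaHCO3 in EtOAc should hydrogenolyse and saturate it to the 9-ketone F4.
- KN(SiMe3)2 and PhNTf2 (THF, −78 °C) should give the tetrasubstituted enol triflate F5, since only C8 can enolize.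
- B-alkyl Suzuki–Miyaura coupling with borane 21 (PdCl2(dppf), Cs2CO3, DMF/THF/H2O, 50 °C) should give the silyl ether F6.
- 1 M HCl in THF frees the allylic alcohol F7, and Ac2O/pyridine rejoins the route at 29.

**Step 16.**
- What may go wrong: the side-chain allylic acetate may also ionize. The allyl cation may lose a proton to give dienes, be captured by the C13 alkene, or take hydride at the wrong terminus.
- Fallback: elimination and concerted hydrogen transfer instead of a cation/hydride pair. It sets out from 28.
- Martin sulfurane (Ph2S[OC(CF3)2Ph]2, CH2Cl2, 0 °C) should remove water toward C6, the only β-hydrogen, and give the homoannular 6,8-diene F8.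
- Diimide (2-nitrobenzenesulfonyl hydrazide, Et3N, CH2Cl2, rt) should reduce the only disubstituted alkene, C6=C7, by 1,2-addition, and the route is rejoined at 29.

**Further compounds**
F1 | step 7 | dimethyl (6S)-2-bromo-6-ethenyl-2,6-dimethylheptanedioate | COC(=O)[C@@](C)(CCCC(C)(Br)C(=O)OC)C=C
F2 | step 7 | dimethyl (6S)-2-bromo-2,6-dimethyl-6-[(1E)-3-oxopent-1-en-1-yl]heptanedioate | COC(=O)[C@@](C)(CCCC(C)(Br)C(=O)OC)/C=C/C(=O)CC
F3 | step 13 | methyl (1S,4aS,8aR)-1,4a,6-trimethyl-5-oxo-7-(trifluoromethylsulfonyloxy)-1,2,3,4,4a,5,8,8a-octahydronaphthalene-1-carboxylate | COC(=O)[C@@]1(C)CCC[C@]2(C)C(=O)C(C)=C(OS(=O)(=O)C(F)(F)F)C[C@@H]12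
F4 | step 13 | methyl (1S,4aS,8aR)-1,4a,6-trimethyl-5-oxodecahydronaphthalene-1-carboxylate (epimers at C8) | COC(=O)[C@@]1(C)CCC[C@]2(C)C(=O)C(C)CC[C@@H]12
F5 | step 13 | methyl (1S,4aS,8aR)-1,4a,6-trimethyl-5-(trifluoromethylsulfonyloxy)-1,2,3,4,4a,7,8,8a-octahydronaphthalene-1-carboxylate | COC(=O)[C@@]1(C)CCC[C@]2(C)C(OS(=O)(=O)C(F)(F)F)=C(C)CC[C@@H]12
F6 | step 13 | methyl 15-(triethylsilyloxy)labda-8,13E-dien-19-oate | COC(=O)[C@@]1(C)CCC[C@]2(C)C(CC/C(C)=C/CO[Si](CC)(CC)CC)=C(C)CC[C@@H]12
F7 | step 13 | methyl 15-hydroxylabda-8,13E-dien-19-oate | COC(=O)[C@@]1(C)CCC[C@]2(C)C(CC/C(C)=C/CO)=C(C)CC[C@@H]12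
F8 | step 16 | methyl 15-acetoxylabda-6,8,13E-trien-19-oate | COC(=O)[C@@]1(C)CCC[C@]2(C)C(CC/C(C)=C/COC(C)=O)=C(C)C=C[C@@H]12
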